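The amounts in these flasks are best followed as the fraction of substrate left, f, and not as the fraction made. With substrate at starting concentration c and reagent charged at 1.00 equiv, the two fall together as long as the first step is the one that uses reagent, and 1/f then grows in a straight line with time.

| flask | substrate | reagent | remark | time |
|---|---|---|---|---|
| amber | 0.0030 M | 1 equiv | run made earlier |  |
| green | 0.026 M | 1 equiv | run made earlier |  |
| epsilon | 0.0050 M | 1.00 equiv |  | 10 h |
| theta | 0.010 M | 1.00 equiv |  | 10 h |
| alpha | 0.020 M | 1.00 equiv |  | 10 h |
| zeta | 0.040 M | 1.00 equiv |  | 10 h |

- amber (time / h: first product / %, bis adduct / %): 1.33: 1.7, 0.2; 3.00: 3.4, 0; 4.00: 4.4, 0.9; 6.00: 6.5, 0.6; 8.00: 9.1, 0.6; 10.0: 11.1, 0.3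
- green (time / h: first product / %, bis adduct / %): 1.33: 11.7, 0.8; 3.00: 19.2, 2.7; 4.00: 21.6, 4.3; 6.00: 23.8, 6.8; 8.00: 25.1, 8.5; 10.0: 26.8, 10.9

(each reading ± 0.5 percentage points)

1. share of first product in all that became first product or bis adduct or over-reaction product for epsilon, theta, alpha, zeta, in this order
2. the course of these numbers from the first flask to the last (hardly changes / falls, then rises / rises, then falls / rises all the way / falls all the way)

- "hardly changes" means that all values lie within two and a half points (for a concentration: within two and a half percent of the largest)

The first setting is time. By hand, for equal charges of substrate and reagent and a first step of rate constant k,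

f = 1/(1 + τ), with τ = k·c·t,

so doubling t doubles the dimensionless time τ, the second-order clock of the flask. The second setting is concentration, and by hand it acts on τ exactly as time does. The runs bear this out: amber at 10.0 h and green at 1.33 h have c·t of 108 M·s and 124 M·s, and they read 11.1% and 11.7% of first product, with a scatter of 0.5 percentage points. The reagent charge stays at 1.00 equiv in the four new flasks and is not turned.

Amber, taking what it shows as the whole turnover, gives a reading of k:

k = 4.29 M⁻¹ h⁻¹

At 10 h the clock then stands at:

epsilon 0.214, theta 0.429, alpha 0.858, zeta 1.72

Green at 10.0 h stands at 1.12, so 52.8% of its substrate should have turned over, yet first product and bis adduct together read 37.7%. Counting the gap as over-reaction product, the share of first product in green is 50.8%. Alpha's clock stands below green's and zeta's above it, so this reckoning expects a share that falls from flask to flask and passes 50.8% between alpha and zeta.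

The forecast gives 85%, 73%, 58% and 41%, so falls all the way, holding that “share depends only on c·t”.

The flasks give 81.9%, 70.1%, 56.6% and 45.5%: the share falls all the way.

    reagent + first product → bis adduct + by-product (k = 3.90 M⁻¹ h⁻¹)
    reagent + first product → over-reaction product (k = 5.10 M⁻¹ h⁻¹)
    substrate + reagent → first product + by-product (k = 4.60 M⁻¹ h⁻¹)

In zeta the clock of 1.72 gives 36.8% of substrate left, but the flask holds 44.9%, with reagent down to 14.8% of its charge. That shrinking supply of reagent is the main reason zeta keeps a share of 45.5%: without it, the same flask gives 16.3%. Theta, with 60% of its reagent left, stands at a clock of 0.429, which gives 70.0% of substrate left, and the flask holds 69.6%.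

Readings and results were computed from invented constants; the scatter is artificial.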